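**Assumption:** the target SMILES has no stereocentre, and its only non-aromatic ring alkene is held cis by the ring. The compound is therefore achiral and no stereocontrol is needed.

## Retrosynthetic overview

1. The pyran C–O bond is opened by a retro-oxa-6π step to an ortho-quinone methide, which comes from dehydration of a 5-(1-hydroxy-3-methylbut-2-enyl)resorcinol ketone.
2. The resorcinol ring A is disconnected by a [4+2]/aromatisation into a 1-methoxy-1,3-bis(silyloxy)diene (carrying the prenyl group and the silyloxy-allyl side chain) and a terminal ynone carrying the 4-hydroxyphenethyl chain.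
3. Ring order in the forward sense: ring A first, then the pyran ring, both in the same flask; ring B is bought.
4. The diene comes from methyl acetoacetate by α-prenylation, γ-aldol addition to prenal and tris-silylation.
5. The ynone comes from methyl 3-(4-hydroxyphenyl)propanoate through a Weinreb amide made in situ and ethynylmagnesium bromide.

## Route

**Step 1**
Reactants: 1 methyl acetoacetate; 2 prenyl bromide (1-bromo-3-methylbut-2-ene)
Product: 3 methyl 2-acetyl-5-methylhex-4-enoate (racemic)
Conditions: K2CO3 (1.2 equiv), acetone, reflux, 12 h (1 in 1.5-fold excess)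
Reagents that add atoms: none
Why: Acetoacetic ester C-alkylation (SN2 of the potassium enolate on a primary allylic bromide) puts the prenyl group on the carbon that becomes C8 of the chromene; the new stereocentre is racemic and is erased when this carbon becomes aromatic.

**Step 2**
Reactants: 3 methyl 2-acetyl-5-methylhex-4-enoate; 4 prenal (3-methylbut-2-enal)
Product: 5 methyl 5-hydroxy-7-methyl-2-(3-methylbut-2-en-1-yl)-3-oxooct-6-enoate (diastereomer mixture)
Conditions: LDA (2.2 equiv), THF, 0 °C; then 4 (1.1 equiv), −78 °C, 30 min; AcOH quench at −78 °C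
Reagents that add atoms: none
Why: Huckin–Weiler dianion aldol reaction, in which the γ-carbanion of the β-keto ester dianion adds 1,2 to the enal; both stereocentres form unselectively and are destroyed in step 5.

**Step 3**
Reactants: 5 methyl 5-hydroxy-7-methyl-2-(3-methylbut-2-en-1-yl)-3-oxooct-6-enoate
Product: 7 1-methoxy-7-methyl-2-(3-methylbut-2-en-1-yl)-1,3,5-tris(trimethylsilyloxy)octa-1,3,6-triene (geometric isomer mixture; used crude), via bis-silyl enoate 6 (not isolated)
Conditions: LDA (2.1 equiv), THF, −78 °C; TMSCl (2.2 equiv), −78 → 0 °C; then LDA (1.2 equiv), −78 °C, 1 h; TMSCl (1.3 equiv), −78 → 20 °C; evaporate, pentane, filter under Ar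
Reagents that add atoms: chlorotrimethylsilane (TMSCl), C[Si](C)(C)Cl
Why: Stepwise enolate O-silylation (first the alkoxide and the β-keto ester enolate, then the kinetic γ-dienolate of silyl enol ether 6) gives a Chan–Brassard-type 1-methoxy-1,3-bis(silyloxy)diene; retro-aldol of the lithium aldolate would have to regenerate the high-energy dianion and is negligible at −78 °C, and the silyloxy stereocentre stays unselective and irrelevant.

**Step 4**
Reactants: 8 methyl 3-(4-hydroxyphenyl)propanoate; 9 N,O-dimethylhydroxylamine hydrochloride; 10 ethynylmagnesium bromide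
Product: 12 1-(4-hydroxyphenyl)pent-4-yn-3-one, via Weinreb amide 11 (not isolated)
Conditions: 9 (1.5 equiv), iPrMgCl (4.5 equiv), THF, −20 → 0 °C; then 10 (3 equiv), 0 → 20 °C; inverse quench into cold aq NaHSO4
Reagents that add atoms: none
Why: Ester-to-Weinreb-amide exchange with the chloromagnesium amide, followed by acyl substitution with the alkynyl Grignard reagent, where the chelated tetrahedral intermediate stops over-addition and the phenol is carried as its magnesium phenoxide; the cold acidic inverse quench keeps the released amine from adding to the ynone, and no stereocentre is formed.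

**Step 5**
Reactants: 12 1-(4-hydroxyphenyl)pent-4-yn-3-one; 13 N,O-bis(trimethylsilyl)acetamide (BSA); 7 1-methoxy-7-methyl-2-(3-methylbut-2-en-1-yl)-1,3,5-tris(trimethylsilyloxy)octa-1,3,6-triene
Product: 18 1-[7-hydroxy-2,2-dimethyl-8-(3-methylbut-2-en-1-yl)-2H-chromen-6-yl]-3-(4-hydroxyphenyl)propan-1-one (the target), via aryl trimethylsilyl ether 14 (not isolated), via cyclohexa-1,4-diene cycloadduct 15 (not isolated), via benzylic alcohol 16 (not isolated), via ortho-quinone methide 17 (not isolated)
Conditions: 13 (1.0 equiv), PhMe, 20 °C, 1 h; 7 (1.5 equiv), 20 → 80 °C, 12 h; then CSA (0.3 equiv), MeOH–CH2Cl2, 0 → 20 °C, 2 h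
Reagents that add atoms: none
Why: Proposed new method: a regioselective Diels–Alder benzannulation of the 1-methoxy-1,3-bis(silyloxy)diene with the alkynone (the nucleophilic C4 of 7 bonds to the alkyne CH terminus and the ketene-acetal carbon to the acyl-bearing carbon, so collapse of the silyl ketal in 15 with loss of MeOSiMe3 leaves one OH ortho and the other oxygen para to the ketone with the prenyl group between them) is merged with acid-triggered dehydration of the doubly activated o-hydroxybenzylic allylic alcohol 16 to ortho-quinone methide 17 and its oxa-6π electrocyclisation, so that ring A and the pyran ring form in one flask; the closest known reaction types are the Brassard/Chan-diene–alkyne Diels–Alder aromatisation and the chromium-carbene benzannulation/o-quinone methide/electrocyclisation cascade to chromenes, and no stereocentre is created.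

Excess 7 is hydrolysed back to 5 in the acid stage and is removed by chromatography.

## Compound list

1 | methyl acetoacetate | CC(=O)CC(=O)OC | starting material
2 | prenyl bromide (1-bromo-3-methylbut-2-ene) | CC(C)=CCBr | starting material
3 | methyl 2-acetyl-5-methylhex-4-enoate (racemic) | CC(=O)C(CC=C(C)C)C(=O)OC | intermediate (isolated)
4 | prenal (3-methylbut-2-enal) | CC(C)=CC=O | starting material
5 | methyl 5-hydroxy-7-methyl-2-(3-methylbut-2-en-1-yl)-3-oxooct-6-enoate (diastereomer mixture) | COC(=O)C(CC=C(C)C)C(=O)CC(O)C=C(C)C | intermediate (isolated)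
6 | methyl 7-methyl-2-(3-methylbut-2-en-1-yl)-3,5-bis(trimethylsilyloxy)octa-2,6-dienoate (racemic, alkene geometry not controlled) | COC(=O)C(CC=C(C)C)=C(O[Si](C)(C)C)CC(O[Si](C)(C)C)C=C(C)C | intermediate (not isolated)
7 | 1-methoxy-7-methyl-2-(3-methylbut-2-en-1-yl)-1,3,5-tris(trimethylsilyloxy)octa-1,3,6-triene (racemic, geometric isomer mixture) | COC(O[Si](C)(C)C)=C(CC=C(C)C)C(O[Si](C)(C)C)=CC(O[Si](C)(C)C)C=C(C)C | intermediate (isolated crude)
8 | methyl 3-(4-hydroxyphenyl)propanoate | COC(=O)CCc1ccc(O)cc1 | starting material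
9 | N,O-dimethylhydroxylamine hydrochloride | CNOC.Cl | starting material
10 | ethynylmagnesium bromide (0.5 M in THF) | C#C[Mg]Br | starting material
11 | 3-(4-hydroxyphenyl)-N-methoxy-N-methylpropanamide (in the flask as its magnesium phenoxide) | CON(C)C(=O)CCc1ccc(O)cc1 | intermediate (not isolated)
12 | 1-(4-hydroxyphenyl)pent-4-yn-3-one | C#CC(=O)CCc1ccc(O)cc1 | intermediate (isolated)
13 | N,O-bis(trimethylsilyl)acetamide | CC(=N[Si](C)(C)C)O[Si](C)(C)C | starting material
14 | 1-[4-(trimethylsilyloxy)phenyl]pent-4-yn-3-one | C#CC(=O)CCc1ccc(O[Si](C)(C)C)cc1 | intermediate (not isolated)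
15 | Diels–Alder adduct: 1-[6-methoxy-3-(3-methyl-1-(trimethylsilyloxy)but-2-en-1-yl)-5-(3-methylbut-2-en-1-yl)-4,6-bis(trimethylsilyloxy)cyclohexa-1,4-dien-1-yl]-3-[4-(trimethylsilyloxy)phenyl]propan-1-one (stereoisomer mixture) | COC1(O[Si](C)(C)C)C(C(=O)CCc2ccc(O[Si](C)(C)C)cc2)=CC(C(O[Si](C)(C)C)C=C(C)C)C(O[Si](C)(C)C)=C1CC=C(C)C | intermediate (not isolated)
16 | 1-[2,4-dihydroxy-5-(1-hydroxy-3-methylbut-2-en-1-yl)-3-(3-methylbut-2-en-1-yl)phenyl]-3-(4-hydroxyphenyl)propan-1-one (racemic) | CC(C)=CCc1c(O)c(C(=O)CCc2ccc(O)cc2)cc(C(O)C=C(C)C)c1O | intermediate (not isolated)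
17 | (6Z)-3-hydroxy-4-[3-(4-hydroxyphenyl)propanoyl]-6-(3-methylbut-2-en-1-ylidene)-2-(3-methylbut-2-en-1-yl)cyclohexa-2,4-dien-1-one | CC(C)=CCC1=C(O)C(C(=O)CCc2ccc(O)cc2)=C/C(=C/C=C(C)C)C1=O | intermediate (not isolated)
18 | 1-[7-hydroxy-2,2-dimethyl-8-(3-methylbut-2-en-1-yl)-2H-chromen-6-yl]-3-(4-hydroxyphenyl)propan-1-one (achiral) | CC(C)=CCc1c(O)c(C(=O)CCc2ccc(O)cc2)cc2c1OC(C)(C)C=C2 | target

## Step count and risk

Total steps: 5. Longest linear sequence: 4 steps (1 → 2 → 3 → 5); step 4 is a one-step side branch.

**The three steps most likely to fail**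

**Step 5 (cycloaddition/aromatisation/electrocyclisation cascade).** The hindered 2,4-disubstituted diene may react slowly with the heat-sensitive ynone 14, giving open-chain Michael products or polymer instead of the cycloadduct. The fallback sets out from 7 and uses the smallest, most reactive alkynone in excess, building the dihydrochalcone chain afterwards. Diene 7 and but-3-yn-2-one (3 equiv, PhMe, 70 °C, then CSA/MeOH as in step 5) give the methyl ketone 1-[7-hydroxy-2,2-dimethyl-8-(3-methylbut-2-en-1-yl)-2H-chromen-6-yl]ethan-1-one F1. Claisen–Schmidt condensation of F1 with 4-hydroxybenzaldehyde (KOH, EtOH–H2O, 20 → 50 °C) gives the chalcone (E)-1-[7-hydroxy-2,2-dimethyl-8-(3-methylbut-2-en-1-yl)-2H-chromen-6-yl]-3-(4-hydroxyphenyl)prop-2-en-1-one F2. Copper hydride conjugate reduction of the enone alone (Stryker's reagent cat., PMHS, PhMe, then fluoride work-up) leaves the chromene and prenyl alkenes untouched and comes back to the route at 18.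

**Step 3 (tris-silylation to diene 7).** The γ-lithiated species carries a β-silyloxy group and may eliminate, and C-silylation or partial silylation would spoil a diene that cannot be chromatographed. The fallback sets out from 3 and drops the oxygenated side chain from the diene, so the two rings are formed in separate steps. Compound 3 with TMSCl/Et3N (PhH, 20 °C) gives the silyl enol ether methyl 5-methyl-2-[1-(trimethylsilyloxy)ethylidene]hex-4-enoate F3. LDA then TMSCl (THF, −78 °C) converts F3 into the diene 1-methoxy-2-(3-methylbut-2-en-1-yl)-1,3-bis(trimethylsilyloxy)buta-1,3-diene F4. Diels–Alder reaction of F4 with 14 (made from 12 and 13 as in step 5; PhMe, 80 °C, then CSA/MeOH) gives the resorcinol ketone 1-[2,4-dihydroxy-3-(3-methylbut-2-en-1-yl)phenyl]-3-(4-hydroxyphenyl)propan-1-one F5. Condensation of F5 with prenal 4 (ethylenediamine diacetate cat., xylene, reflux; Knoevenagel/oxa-6π at the only free position ortho to the 4-OH) comes back to the route at 18.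

**Step 4 (one-pot ester → Weinreb amide → ynone with a free phenol).** Incomplete amide formation, or addition of the released amine or the phenoxide to the terminal ynone, would lower the yield. The fallback sets out from 8 and reaches the ynone by carbonyl addition and oxidation instead of acyl substitution. DIBAL-H (2.2 equiv, CH2Cl2, −78 °C) reduces 8 to the aldehyde 3-(4-hydroxyphenyl)propanal F6. Addition of 10 (2.5 equiv, THF, 0 °C) to F6 gives the propargylic alcohol 1-(4-hydroxyphenyl)pent-4-yn-3-ol F7. Oxidation of F7 with activated MnO2 (CH2Cl2, 20 °C), which is selective for the propargylic alcohol, comes back to the route at 12.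

## Further compounds

F1 | step 5 | 1-[7-hydroxy-2,2-dimethyl-8-(3-methylbut-2-en-1-yl)-2H-chromen-6-yl]ethan-1-one | CC(C)=CCc1c(O)c(C(C)=O)cc2c1OC(C)(C)C=C2
F2 | step 5 | (E)-1-[7-hydroxy-2,2-dimethyl-8-(3-methylbut-2-en-1-yl)-2H-chromen-6-yl]-3-(4-hydroxyphenyl)prop-2-en-1-one | CC(C)=CCc1c(O)c(C(=O)/C=C/c2ccc(O)cc2)cc2c1OC(C)(C)C=C2
F3 | step 3 | methyl 5-methyl-2-[1-(trimethylsilyloxy)ethylidene]hex-4-enoate | COC(=O)C(CC=C(C)C)=C(C)O[Si](C)(C)C
F4 | step 3 | 1-methoxy-2-(3-methylbut-2-en-1-yl)-1,3-bis(trimethylsilyloxy)buta-1,3-diene | COC(O[Si](C)(C)C)=C(CC=C(C)C)C(=C)O[Si](C)(C)C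
F5 | step 3 | 1-[2,4-dihydroxy-3-(3-methylbut-2-en-1-yl)phenyl]-3-(4-hydroxyphenyl)propan-1-one | CC(C)=CCc1c(O)ccc(C(=O)CCc2ccc(O)cc2)c1O
F6 | step 4 | 3-(4-hydroxyphenyl)propanal | O=CCCc1ccc(O)cc1
F7 | step 4 | 1-(4-hydroxyphenyl)pent-4-yn-3-ol (racemic) | C#CC(O)CCc1ccc(O)cc1
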